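**Retrosynthetic overview**
1. Target 16 ⇐ hydrolysis of enol lactone 15 ⇐ allyl-to-prenyl cross-metathesis of 14.
2. Key C–C bond: C6–allyl of 14. Phenol 12 is oxidised with PhI(OAc)2 so that C6, normally the nucleophilic phloroglucinol carbon, becomes an electrophilic enolonium-type centre and is captured by the nucleophilic terminus of allyltrimethylsilane. This dearomatises the carbocycle and creates the quaternary centre.
3. 12 ⇐ 10 + cinnamaldehyde (chiral carbene, oxidative annulation at C8/O7, benzylic centre); 10 ⇐ chromanone 9 + aldehyde 5 (reductive C6-alkylation).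
4. 9 ⇐ 8 (quinine-catalysed oxa-Michael closure, cis C2/C3) ⇐ phloroglucinol + tigloyl chloride; 5 ⇐ (1S,5S)-verbenone (cyclobutane from the chiral pool).
5. Ring order: cyclobutane and benzene ring bought; pyranone ring (step 5); temporary lactone ring (step 7); carbocycle dearomatised last (step 8); lactone opened in step 10.

Assumption: the target is drawn as one enol tautomer of an equilibrating β-triketone, and commercial (1S,5S)-verbenone is taken as enantiopure (otherwise acid 2 is recrystallised to full ee).

Chromanone numbering (O1, C2–C8a) is used for ring positions in the steps.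

Step 1
Reactants: 1 (1S,5S)-(−)-verbenone
Product: 2 (1S,3R)-3-acetyl-2,2-dimethylcyclobutane-1-carboxylic acid (cis-pinononic acid)
Conditions: RuCl3·xH2O (2 mol%), NaIO4 (4.2 equiv), MeCN/EtOAc/H2O, 20 °C
Reagents that add atoms: sodium periodate (NaIO4) [Na+].[O-]I(=O)(=O)=O; water O
Why: Ru-catalysed oxidative cleavage of the enone C=C (RuO4 formed in situ) with oxidative loss of the α-keto-acid carbon gives the keto acid; both stereocentres are the bridgeheads of 1 and are untouched, the bicycle guaranteeing the cis-1,3 relationship.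

Step 2
Reactants: 2 cis-pinononic acid
Product: 3 (1S,3S)-2,2-dimethyl-3-(prop-1-en-2-yl)cyclobutane-1-carboxylic acid
Conditions: Ph3PCH3Br (2.5 equiv), KOtBu (3.5 equiv), THF, 0 to 20 °C; then aq. HCl
Reagents that add atoms: methyltriphenylphosphonium bromide C[P+](c1ccccc1)(c1ccccc1)c1ccccc1.[Br-]
Why: Wittig methylenation of the methyl ketone on the potassium carboxylate; the ring stereocentres are not involved and the cis-1,3-disubstituted cyclobutane is the thermodynamic isomer, so the ketone α-centre is not at risk.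

Step 3
Reactants: 3 isopropenyl acid
Product: 5 (1S,3S)-2,2-dimethyl-3-(prop-1-en-2-yl)cyclobutane-1-carbaldehyde, via acyl imidazole 4 (not isolated)
Conditions: CDI (1.1 equiv), CH2Cl2, 20 °C; then iBu2AlH (2.1 equiv), −78 °C; aq. tartaric acid
Reagents that add atoms: none
Why: one-pot activation and partial reduction (acyl imidazole, then hydride): the tetrahedral aluminium adduct survives until work-up so reduction stops at the aldehyde, and the α-stereocentre is retained as in the same reduction of α-amino acids to α-amino aldehydes.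

Step 4
Reactants: 6 phloroglucinol; 7 tigloyl chloride
Product: 8 (E)-2-methyl-1-(2,4,6-trihydroxyphenyl)but-2-en-1-one
Conditions: AlCl3 (3 equiv), PhNO2, 0 to 20 °C, short contact; cold aq. HCl
Reagents that add atoms: none
Why: Friedel–Crafts C-acylation of the symmetric triol (only one product possible); the cold, short reaction keeps the chelated aryl enone from cyclising; no stereocentre is formed.

Step 5
Reactants: 8 tigloylphloroglucinol
Product: 9 (2R,3S)-5,7-dihydroxy-2,3-dimethylchroman-4-one (cis)
Conditions: (−)-quinine (10 mol%), PhCl/THF, 20 °C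
Reagents that add atoms: none
Why: cinchona-alkaloid-catalysed enantioselective intramolecular oxa-Michael addition (6-endo closure): the quinuclidine-bound phenol adds to one face of the tigloyl β-carbon and sets C2 (R), and kinetic protonation of the enol anti to the pseudo-axial 2-methyl sets C3 (S), giving the cis isomer as known for 8-tigloyl-7-hydroxycoumarins; the two ortho hydroxyls are equivalent.

Step 6
Reactants: 9 cis-chromanone; 5 cyclobutane aldehyde
Product: 10 (2R,3S)-6-{[(1R,3S)-2,2-dimethyl-3-(prop-1-en-2-yl)cyclobutyl]methyl}-5,7-dihydroxy-2,3-dimethylchroman-4-one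
Conditions: L-proline (20 mol%), diethyl 2,6-dimethyl-1,4-dihydropyridine-3,5-dicarboxylate (1.1 equiv), CH2Cl2/EtOH, 25–40 °C
Reagents that add atoms: none
Why: organocatalytic three-component reductive alkylation (Knoevenagel condensation to the ortho-quinone methide, then transfer hydrogenation from the dihydropyridine); C6, flanked by two hydroxyls, is the most nucleophilic carbon of 5,7-dihydroxychromanones (their Mannich reactions are C6-selective), no stereocentre is formed, and the near-neutral medium keeps cis C3 and the aldehyde α-centre (any C8 isomer is removed by chromatography).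

Step 7
Reactants: 10 C6-alkylated chromanone; 11 (E)-cinnamaldehyde
Product: 12 (2R,3S,10S)-6-{[(1R,3S)-2,2-dimethyl-3-(prop-1-en-2-yl)cyclobutyl]methyl}-5-hydroxy-2,3-dimethyl-10-phenyl-2,3,9,10-tetrahydro-4H,8H-pyrano[2,3-f]chromene-4,8-dione (lactone from C8 to O7)
Conditions: cis-2-mesityl-5a,10b-dihydro-4H,6H-indeno[2,1-b][1,2,4]triazolo[4,3-d][1,4]oxazin-2-ium tetrafluoroborate (10 mol%, using the enantiomer that gives (10S)-12), 3,3',5,5'-tetra-tert-butyldiphenoquinone (1.2 equiv), K2CO3 (20 mol%), THF, 25 °C
Reagents that add atoms: none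
Why: oxidative N-heterocyclic-carbene catalysis: the Breslow intermediate is oxidised to the α,β-unsaturated acyl azolium, the only free ring carbon C8 adds to its β-carbon (Friedel–Crafts-type Michael addition) and O7 is acylated to close the lactone and release the carbene; the aminoindanol backbone blocks one face of the acceptor and sets the benzylic centre (S) (the observed sense settles the choice of salt enantiomer); the 5-OH is chelated to C4=O and stays free.

Step 8
Reactants: 12 lactone phenol
Product: 14 (2R,3S,6R,10S)-6-allyl-6-{[(1R,3S)-2,2-dimethyl-3-(prop-1-en-2-yl)cyclobutyl]methyl}-2,3-dimethyl-10-phenyl-2,3,9,10-tetrahydro-4H,8H-pyrano[2,3-f]chromene-4,5,8(6H)-trione, via aryl-λ3-iodane 13 (not isolated)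
Conditions: PhI(OAc)2 (1.1 equiv), allyltrimethylsilane (5 equiv), (CF3)2CHOH/CH2Cl2, −40 to 0 °C; SiO2 separation of the C6 epimers
Reagents that add atoms: allyltrimethylsilane C=CC[Si](C)(C)C
Why: Proposed new method: ligand exchange of the 5-hydroxyl on PhI(OAc)2 gives aryl-λ3-iodane 13, a phenol-derived enolonium (phenoxenium) equivalent in which the ortho carbon C6, ordinarily the nucleophilic carbon of the phloroglucinol, is electrophilic, so the nucleophilic CH2 terminus of the allylsilane bonds to C6 with loss of PhI and the β-silyl cation is desilylated by acetate, giving a non-enolisable 6,6-disubstituted cyclohexa-2,4-dienone that cannot be oxidised again; C6 is favoured over C8 (ring-fusion carbon under the pseudo-axial phenyl) and C4a (acyl-bearing), the closest known reactions being the oxidative Hosomi–Sakurai allylation of alkyl-substituted phenols with PhI(OAc)2 in fluorinated alcohols and the allylation of ketone-derived enolonium species, and because the quaternary centre forms under weak substrate control (dr near 1:1 expected) the (6R) epimer is isolated by chromatography and assigned by correlation with 16 (NOE or crystal structure).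

Step 9
Reactants: 14 6-allyl dienone lactone
Product: 15 (2R,3S,6R,10S)-6-{[(1R,3S)-2,2-dimethyl-3-(prop-1-en-2-yl)cyclobutyl]methyl}-2,3-dimethyl-6-(3-methylbut-2-en-1-yl)-10-phenyl-2,3,9,10-tetrahydro-4H,8H-pyrano[2,3-f]chromene-4,5,8(6H)-trione
Conditions: second-generation Grubbs catalyst (5 mol%), 2-methylbut-2-ene/CH2Cl2, 40 °C
Reagents that add atoms: 2-methylbut-2-ene CC=C(C)C
Why: olefin cross-metathesis of the monosubstituted allyl group with the trisubstituted olefin turns allyl into prenyl, while the 1,1-disubstituted isopropenyl group and the tetrasubstituted ring olefins do not react; no stereocentre is touched.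

Step 10
Reactants: 15 6-prenyl dienone lactone
Product: 16 CNP0328119.1 (target)
Conditions: LiOH (3 equiv), THF/H2O, 0 °C; then 1 M HCl to pH 3
Reagents that add atoms: lithium hydroxide (LiOH) [Li+].[OH-]
Why: hydrolysis of the activated enol lactone: hydroxide attacks the lactone carbonyl and releases the carboxylate and the C7 enolate, which on acidification gives the enolised β-triketone; the triketone is an anion throughout so C3 is not epimerised and no stereocentre is touched.

**Compound list**
1 | (1S,5S)-(−)-verbenone, (1S,5S)-4,6,6-trimethylbicyclo[3.1.1]hept-3-en-2-one | CC1=CC(=O)[C@H]2C[C@@H]1C2(C)C | starting material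
2 | (1S,3R)-3-acetyl-2,2-dimethylcyclobutane-1-carboxylic acid | CC(=O)[C@@H]1C[C@H](C(=O)O)C1(C)C | intermediate
3 | (1S,3S)-2,2-dimethyl-3-(prop-1-en-2-yl)cyclobutane-1-carboxylic acid | C=C(C)[C@@H]1C[C@H](C(=O)O)C1(C)C | intermediate
4 | [(1S,3S)-2,2-dimethyl-3-(prop-1-en-2-yl)cyclobutyl](1H-imidazol-1-yl)methanone (acyl imidazole, not isolated) | C=C(C)[C@@H]1C[C@H](C(=O)n2ccnc2)C1(C)C | intermediate
5 | (1S,3S)-2,2-dimethyl-3-(prop-1-en-2-yl)cyclobutane-1-carbaldehyde | C=C(C)[C@@H]1C[C@H](C=O)C1(C)C | intermediate
6 | phloroglucinol (benzene-1,3,5-triol) | Oc1cc(O)cc(O)c1 | starting material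
7 | tigloyl chloride, (E)-2-methylbut-2-enoyl chloride | C/C=C(\C)C(=O)Cl | starting material
8 | (E)-2-methyl-1-(2,4,6-trihydroxyphenyl)but-2-en-1-one | C/C=C(\C)C(=O)c1c(O)cc(O)cc1O | intermediate
9 | (2R,3S)-5,7-dihydroxy-2,3-dimethylchroman-4-one (cis) | O=C1c2c(O)cc(O)cc2O[C@H](C)[C@@H]1C | intermediate
10 | (2R,3S)-6-{[(1R,3S)-2,2-dimethyl-3-(prop-1-en-2-yl)cyclobutyl]methyl}-5,7-dihydroxy-2,3-dimethylchroman-4-one | C=C(C)[C@@H]1C[C@H](Cc2c(O)cc3O[C@H](C)[C@H](C)C(=O)c3c2O)C1(C)C | intermediate
11 | (E)-cinnamaldehyde | O=C/C=C/c1ccccc1 | starting material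
12 | (2R,3S,10S)-6-{[(1R,3S)-2,2-dimethyl-3-(prop-1-en-2-yl)cyclobutyl]methyl}-5-hydroxy-2,3-dimethyl-10-phenyl-2,3,9,10-tetrahydro-4H,8H-pyrano[2,3-f]chromene-4,8-dione | C=C(C)[C@@H]1C[C@H](Cc2c(O)c3C(=O)[C@@H](C)[C@@H](C)Oc3c4c2OC(=O)C[C@H]4c2ccccc2)C1(C)C | intermediate
13 | O5-[acetoxy(phenyl)-λ3-iodanyl] derivative of 12 (aryl-λ3-iodane, not isolated) | C=C(C)[C@@H]1C[C@H](Cc2c(OI(OC(C)=O)c5ccccc5)c3C(=O)[C@@H](C)[C@@H](C)Oc3c4c2OC(=O)C[C@H]4c2ccccc2)C1(C)C | intermediate
14 | (2R,3S,6R,10S)-6-allyl-6-{[(1R,3S)-2,2-dimethyl-3-(prop-1-en-2-yl)cyclobutyl]methyl}-2,3-dimethyl-10-phenyl-2,3,9,10-tetrahydro-4H,8H-pyrano[2,3-f]chromene-4,5,8(6H)-trione | C=C(C)[C@@H]1C[C@H](C[C@@]2(CC=C)C(=O)C3=C(O[C@H](C)[C@H](C)C3=O)C4=C2OC(=O)C[C@H]4c2ccccc2)C1(C)C | intermediate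
15 | (2R,3S,6R,10S)-6-{[(1R,3S)-2,2-dimethyl-3-(prop-1-en-2-yl)cyclobutyl]methyl}-2,3-dimethyl-6-(3-methylbut-2-en-1-yl)-10-phenyl-2,3,9,10-tetrahydro-4H,8H-pyrano[2,3-f]chromene-4,5,8(6H)-trione | C=C(C)[C@@H]1C[C@H](C[C@@]2(CC=C(C)C)C(=O)C3=C(O[C@H](C)[C@H](C)C3=O)C4=C2OC(=O)C[C@H]4c2ccccc2)C1(C)C | intermediate
16 | CNP0328119.1: (3S)-3-phenyl-3-[(2R,3S,6R)-6-{[(1R,3S)-2,2-dimethyl-3-(prop-1-en-2-yl)cyclobutyl]methyl}-4-hydroxy-2,3-dimethyl-6-(3-methylbut-2-en-1-yl)-5,7-dioxo-chromen-8-yl]propanoic acid (enolised β-triketone) | C=C(C)[C@@H]1C[C@H](C[C@@]2(CC=C(C)C)C(=O)C3=C(O)[C@@H](C)[C@@H](C)OC3=C([C@@H](CC(=O)O)c3ccccc3)C2=O)C1(C)C | target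

**Totals and risks**
Total steps: 10. Longest linear sequence: 8 (1 → 2 → 3 → 5 → 10 → 12 → 14 → 15 → 16).

Most likely to fail, in order:

- **Step 8.** The trivalent-iodine dearomatisation has no precedent on an acyl-phloroglucinol. Acetate capture at C6, attack at C8, or oxidation of the isopropenyl group may compete, and the C6 epimers must be separated. Fallback: setting out from 12, the 5-hydroxyl is acylated with allyl chloroformate (pyridine, DMAP, CH2Cl2) to give the 5-O-allyl carbonate F1. Pd(PPh3)4 (zerovalent palladium, THF, 25 °C) then effects decarboxylative Tsuji–Trost transfer of the allyl group from oxygen to C6 under neutral conditions. This returns to the route at 14 with the same epimer separation.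

- **Step 7.** The acyl azolium may O-acylate the 7-hydroxyl instead of bonding to C8, or give low face selectivity with this hindered phenol. Fallback: setting out from 10, C8 adds to 5-benzylidene-2,2-dimethyl-1,3-dioxane-4,6-dione under a quinine- or quinidine-derived squaramide (whichever delivers the (S) benzylic centre; CH2Cl2, 0 °C) to give the Meldrum's acid adduct F2. Heating F2 in toluene closes the lactone onto O7 with loss of acetone and CO2. This returns at 12, with the benzylic epimers separable if selectivity is incomplete.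

- **Step 6.** The condensation may go partly at C8 or stall with the α-branched aldehyde. Fallback: setting out from 8 (with 5), the same proline and dihydropyridine reductive alkylation is run on the still symmetric open-chain triol, where both free ring carbons are equivalent, to give the alkylated aryl enone F3. The quinine-catalysed oxa-Michael closure of F3 is then expected to use the hydroxyl next to the unsubstituted ring carbon, since the hydroxyl beside the new alkyl group is buttressed into the chelate with the ketone. This returns at 10.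

**Further compounds**
F1 | step 8 | 5-O-allyloxycarbonyl derivative of 12 (allyl aryl carbonate) | C=C(C)[C@@H]1C[C@H](Cc2c(OC(=O)OCC=C)c3C(=O)[C@@H](C)[C@@H](C)Oc3c4c2OC(=O)C[C@H]4c2ccccc2)C1(C)C
F2 | step 7 | 5-{(S)-phenyl[C8 of 10]methyl}-2,2-dimethyl-1,3-dioxane-4,6-dione (Meldrum's acid adduct of 10 at C8) | C=C(C)[C@@H]1C[C@H](Cc2c(O)c3C(=O)[C@@H](C)[C@@H](C)Oc3c(c2O)[C@H](c2ccccc2)C2C(=O)OC(C)(C)OC2=O)C1(C)C
F3 | step 6 | (E)-1-(3-{[(1R,3S)-2,2-dimethyl-3-(prop-1-en-2-yl)cyclobutyl]methyl}-2,4,6-trihydroxyphenyl)-2-methylbut-2-en-1-one | C=C(C)[C@@H]1C[C@H](Cc2c(O)cc(O)c(C(=O)/C(C)=C/C)c2O)C1(C)C
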